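**Strategy.** The ten-membered ring is not closed from a chain but grown from a cyclohexene. C-1 to C-6 of the target (germacrane numbering; C-6 is the lactone carbinol), including the cis C-3=C-4 alkene and C-2 masked as a dimethyl ketal, are assembled as a quinone-monoketal-derived cyclohexenol carrying isopropenyl on C-1 and an (E)-2-alkoxyvinyl group on carbinol carbon C-6. An anionic oxy-Cope rearrangement then forms the C-8–C-9 bond, which lies β to the C-6 carbonyl and allylic to the new (E)-C-1=C-10 alkene, cleaves C-1–C-6, transfers chirality to C-8 and releases a C-6/C-7 enolate that is alkylated in the same flask with the future lactone carbons C-11/C-12.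

Key step: step 11

Remark: atom numbers in the text refer to the target (ring C-1 to C-10; C-2 ketone, C-5 hydroxyl carbon, C-6 lactone carbinol, C-7 ring-fusion carbon, C-8 ester carbinol, C-9 CH2, C-14/C-15 methyls on C-10/C-4, C-11 to C-13 methylenelactone carbons); the acyl group is taken as (E)-2-methylbut-2-enoyl as drawn.

**Step 1**
Reactants: 1 4-methoxy-2-methylphenol
Product: 2 4,4-dimethoxy-2-methylcyclohexa-2,5-dien-1-one
Conditions: PhI(OAc)2, MeOH, 0 °C
Reagents that add atoms: methanol, CO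
Why: Oxidative dearomatisation of a para-methoxyphenol by a hypervalent iodine reagent in methanol gives the quinone monoketal, which carries C-2 of the target at the ketone oxidation level in masked form; no stereocenter is formed.

**Step 2**
Reactants: 2 4,4-dimethoxy-2-methylcyclohexa-2,5-dien-1-one; 3 isopropenylboronic acid pinacol ester
Product: 4 (5R)-4,4-dimethoxy-2-methyl-5-(prop-1-en-2-yl)cyclohex-2-en-1-one
Conditions: [Rh(C2H4)2Cl]2 (2.5 mol %), (R)-BINAP, KOH (0.5 equiv), 1,4-dioxane/H2O 10:1, 50 °C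
Reagents that add atoms: none
Why: Hayashi–Miyaura asymmetric 1,4-addition, in which the isopropenylrhodium species adds to the enone arm that lacks the α-methyl group and (R)-BINAP, by analogy with its known sense on cyclohex-2-enone, should deliver the alkenyl group to the face giving the (R) centre (future C-1).

**Step 3**
Reactants: 4 (5R)-4,4-dimethoxy-2-methyl-5-(prop-1-en-2-yl)cyclohex-2-en-1-one
Product: 6 (5S,6S)-4,4-dimethoxy-2-methyl-5-(prop-1-en-2-yl)-6-(triethylsilyloxy)cyclohex-2-en-1-one, via potassium alkoxide 5 (not isolated)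
Conditions: KHMDS, THF, −78 °C; 2-(phenylsulfonyl)-3-phenyloxaziridine; then Et3SiCl, −78 → 0 °C
Reagents that add atoms: 2-(phenylsulfonyl)-3-phenyloxaziridine, O=S(=O)(c1ccccc1)N1OC1c1ccccc1; chlorotriethylsilane, CC[Si](Cl)(CC)CC
Why: α′-Hydroxylation of the cross-conjugated potassium enolate (the CH2 group is the only enolisable position) by the N-sulfonyloxaziridine anti to the neighbouring isopropenyl group, then O-silylation of alkoxide 5; the configuration at this carbon is of no consequence because it becomes the ketone of 10.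

**Step 4**
Reactants: 6 (5S,6S)-4,4-dimethoxy-2-methyl-5-(prop-1-en-2-yl)-6-(triethylsilyloxy)cyclohex-2-en-1-one
Product: 7 (1S,5S,6S)-4,4-dimethoxy-2-methyl-5-(prop-1-en-2-yl)-6-(triethylsilyloxy)cyclohex-2-en-1-ol
Conditions: NaBH4, CeCl3·7H2O, MeOH, −78 °C
Reagents that add atoms: none
Why: Luche 1,2-reduction with axial hydride delivery should give the all-equatorial allylic alcohol, so that the new (S) carbinol (future C-5) is cis to the isopropenyl group and trans to the silyloxy group.

**Step 5**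
Reactants: 7 (1S,5S,6S)-4,4-dimethoxy-2-methyl-5-(prop-1-en-2-yl)-6-(triethylsilyloxy)cyclohex-2-en-1-ol
Product: 8 tert-butyl{[(1S,5S,6S)-4,4-dimethoxy-2-methyl-5-(prop-1-en-2-yl)-6-(triethylsilyloxy)cyclohex-2-en-1-yl]oxy}dimethylsilane
Conditions: TBSCl, imidazole, DMAP (cat.), DMF, 40 °C
Reagents that add atoms: tert-butyldimethylsilyl chloride, CC(C)(C)[Si](C)(C)Cl
Why: Imidazole-promoted silylation of the secondary allylic alcohol avoids Lewis acids that could ionise the allylic ketal, and the bulky non-chelating silyl ether is needed later for the C-6 reduction; no stereocenter is touched.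

**Step 6**
Reactants: 8 tert-butyl{[(1S,5S,6S)-4,4-dimethoxy-2-methyl-5-(prop-1-en-2-yl)-6-(triethylsilyloxy)cyclohex-2-en-1-yl]oxy}dimethylsilane
Product: 9 (1S,2S,6S)-2-(tert-butyldimethylsilyloxy)-5,5-dimethoxy-3-methyl-6-(prop-1-en-2-yl)cyclohex-3-en-1-ol
Conditions: PPTS (cat.), MeOH, 0 °C
Reagents that add atoms: none
Why: Selective acid-catalysed methanolysis removes the secondary triethylsilyl ether much faster than the tert-butyldimethylsilyl ether, and methanol as solvent returns any ionised ketal to the dimethyl ketal.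

**Step 7**
Reactants: 9 (1S,2S,6S)-2-(tert-butyldimethylsilyloxy)-5,5-dimethoxy-3-methyl-6-(prop-1-en-2-yl)cyclohex-3-en-1-ol
Product: 10 (2S,6S)-2-(tert-butyldimethylsilyloxy)-5,5-dimethoxy-3-methyl-6-(prop-1-en-2-yl)cyclohex-3-en-1-one
Conditions: Dess–Martin periodinane, NaHCO3, CH2Cl2, 0 °C
Reagents that add atoms: none
Why: Dess–Martin oxidation under bicarbonate buffer is neither acidic nor basic, so the β,γ-unsaturated α-silyloxy ketone should form without epimerisation at either α-carbon or conjugation of the isopropenyl group.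

**Step 8**
Reactants: 11 4-methoxybenzyl alcohol; 12 trichloroethylene
Product: 13 1-({[(E)-1,2-dichloroethenyl]oxy}methyl)-4-methoxybenzene
Conditions: KH, THF, 0 → 23 °C
Reagents that add atoms: none
Why: Alkoxide-induced dehydrochlorination of trichloroethylene to dichloroacetylene and anti addition of the alkoxide give the 1,2-dichlorovinyl ether, the standard precursor of an alkoxyacetylide; no stereocenter is formed.

**Step 9**
Reactants: 10 (2S,6S)-2-(tert-butyldimethylsilyloxy)-5,5-dimethoxy-3-methyl-6-(prop-1-en-2-yl)cyclohex-3-en-1-one; 13 1-({[(E)-1,2-dichloroethenyl]oxy}methyl)-4-methoxybenzene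
Product: 15 (1S,2S,6S)-2-(tert-butyldimethylsilyloxy)-5,5-dimethoxy-1-{[(4-methoxybenzyl)oxy]ethynyl}-3-methyl-6-(prop-1-en-2-yl)cyclohex-3-en-1-ol, via lithium alkoxyacetylide 14 (not isolated)
Conditions: 13, n-BuLi (2.1 equiv), THF, −78 → −40 °C; then 10, −78 °C; aq. NH4Cl
Reagents that add atoms: none
Why: Elimination and chlorine–lithium exchange convert 13 into acetylide 14, whose 1,2-addition to the ketone should occur by equatorial attack, trans to both the isopropenyl and the silyloxy group, because the axial trajectory is blocked by the axial methoxy group of the ketal; this sets the tertiary carbinol (future C-6).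

**Step 10**
Reactants: 15 (1S,2S,6S)-2-(tert-butyldimethylsilyloxy)-5,5-dimethoxy-1-{[(4-methoxybenzyl)oxy]ethynyl}-3-methyl-6-(prop-1-en-2-yl)cyclohex-3-en-1-ol
Product: 16 (1R,2S,6S)-2-(tert-butyldimethylsilyloxy)-5,5-dimethoxy-1-{(E)-2-[(4-methoxybenzyl)oxy]ethenyl}-3-methyl-6-(prop-1-en-2-yl)cyclohex-3-en-1-ol
Conditions: LiAlH4, THF, 0 → 23 °C; then H2O, aq. NaOH
Reagents that add atoms: none
Why: Hydroxyl-directed trans-hydroalumination of the propargylic alcohol followed by protonolysis gives the (E)-enol ether, the geometry required for the chirality transfer in step 11; no stereocenter is formed.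

**Step 11**
Reactants: 16 (1R,2S,6S)-2-(tert-butyldimethylsilyloxy)-5,5-dimethoxy-1-{(E)-2-[(4-methoxybenzyl)oxy]ethenyl}-3-methyl-6-(prop-1-en-2-yl)cyclohex-3-en-1-ol; 17 methyl bromoacetate
Product: 19 methyl [(1(10)E,3Z,5S,7R,8S)-5-(tert-butyldimethylsilyloxy)-2,2-dimethoxy-8-(4-methoxybenzyloxy)-4,10-dimethyl-6-oxocyclodeca-1(10),3-dien-7-yl]acetate, via potassium enolate 18 (not isolated)
Conditions: KHMDS (1.2 equiv), 18-crown-6, THF, −78 → 0 °C; then 17, −78 °C; aq. NH4Cl
Reagents that add atoms: none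
Why: KHMDS gives the potassium alkoxide of 16, in which the alkoxyvinyl and isopropenyl groups are trans-diequatorial, and a chair-like [3,3]-sigmatropic shift through C-8=C-7–C-6–C-1–C-10=C-9 (anionic oxy-Cope rearrangement) forms C-8–C-9, breaks C-1–C-6 and gives the ring-expanded enolate 18, which is C-alkylated at C-7 by 17. The closest known reaction type is the anionic oxy-Cope ring expansion of trans-1,2-dialkenylcyclohexanols to (E)-cyclodec-5-enones with trapping of the regiodefined enolate, long used for germacrane-type rings. The ten-membered ring is closed by a four-atom ring expansion (six to ten) through a six-membered cyclic transition state and not by end-to-end cyclisation, the equatorial C-1–C-2 bond in the chair giving the (E)-C-1=C-10 alkene and the cyclohexene supplying the (Z)-C-3=C-4 alkene. C-8 is set by chirality transfer, since the configurations at the carbinol and isopropenyl-bearing carbons fix the sense of the chair and the (E)-enol ether places its oxygen equatorial, which corresponds to (8S); C-7 is set in the alkylation, where the electrophile should enter on the peripheral face of the enolate, anti to the C-8–C-9 ring bond, to give (7R). The step needs the chair pathway to outrun the boat-type shift across C-5–C-6 (disfavoured because the equatorial vinyl group cannot reach C-3), and it needs alkylation to outrun β-elimination of the C-8 alkoxide and 1,2-silyl migration, which low temperature, the crown ether and immediate trapping at −78 °C are chosen to secure.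

**Step 12**
Reactants: 19 methyl [(1(10)E,3Z,5S,7R,8S)-5-(tert-butyldimethylsilyloxy)-2,2-dimethoxy-8-(4-methoxybenzyloxy)-4,10-dimethyl-6-oxocyclodeca-1(10),3-dien-7-yl]acetate
Product: 21 (1(10)E,3Z,5S,6S,7R,8S)-5-(tert-butyldimethylsilyloxy)-2,2-dimethoxy-8-(4-methoxybenzyloxy)germacra-1(10),3-dien-12,6-olide, via hydroxy ester 20 (not isolated)
Conditions: Zn(BH4)2, Et2O, −20 °C; aq. NH4Cl; then DBU (cat.), toluene, 40 °C
Reagents that add atoms: none
Why: Chelation-controlled hydride reduction in which zinc bridges the C-6 carbonyl and the C-8 ether oxygen and hydride adds anti to the axial C-7 side chain of the chelate should give the 1,3-syn (6S) alcohol 20, the same sense that the non-chelating α-silyloxy group favours by the Felkin–Anh model, after which base-catalysed transesterification closes the trans-fused γ-lactone.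

**Step 13**
Reactants: 21 (1(10)E,3Z,5S,6S,7R,8S)-5-(tert-butyldimethylsilyloxy)-2,2-dimethoxy-8-(4-methoxybenzyloxy)germacra-1(10),3-dien-12,6-olide
Product: 24 (1(10)E,3Z,5S,6S,7R,8S)-5-(tert-butyldimethylsilyloxy)-2,2-dimethoxy-8-(4-methoxybenzyloxy)germacra-1(10),3,11(13)-trien-12,6-olide, via Mannich base 22 (not isolated), via ammonium iodide 23 (not isolated)
Conditions: LiHMDS, THF, −78 °C; Me2N=CH2+ I−, −78 → 0 °C; then MeI, MeOH, 23 °C; then aq. NaHCO3, CH2Cl2
Reagents that add atoms: N,N-dimethylmethyleneiminium iodide, C=[N+](C)C.[I-]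
Why: Mannich aminomethylation of the lithium lactone enolate, N-methylation and β-elimination of trimethylamine give the α-methylene lactone, and the transient C-11 stereocenter of 22 and 23 is lost in the elimination.

**Step 14**
Reactants: 24 (1(10)E,3Z,5S,6S,7R,8S)-5-(tert-butyldimethylsilyloxy)-2,2-dimethoxy-8-(4-methoxybenzyloxy)germacra-1(10),3,11(13)-trien-12,6-olide
Product: 25 (1(10)E,3Z,5S,6S,7R,8S)-5-(tert-butyldimethylsilyloxy)-8-hydroxy-2,2-dimethoxygermacra-1(10),3,11(13)-trien-12,6-olide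
Conditions: DDQ, CH2Cl2/aq. pH 7 phosphate buffer 10:1, 0 °C
Reagents that add atoms: none
Why: Oxidative cleavage of the 4-methoxybenzyl ether by DDQ under neutral buffer should leave the silyl ether, the ketal and the alkenes untouched, and C-8 keeps its configuration because the C-8–O bond is not broken.

**Step 15**
Reactants: 25 (1(10)E,3Z,5S,6S,7R,8S)-5-(tert-butyldimethylsilyloxy)-8-hydroxy-2,2-dimethoxygermacra-1(10),3,11(13)-trien-12,6-olide; 26 (E)-2-methylbut-2-enoyl chloride
Product: 27 (1(10)E,3Z,5S,6S,7R,8S)-5-(tert-butyldimethylsilyloxy)-2,2-dimethoxy-8-[(E)-2-methylbut-2-enoyloxy]germacra-1(10),3,11(13)-trien-12,6-olide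
Conditions: Et3N, DMAP (cat.), CH2Cl2, 0 → 23 °C
Reagents that add atoms: none
Why: DMAP-catalysed acylation of the only free hydroxyl group with the acid chloride proceeds with retention at C-8, and the (E)-configured acyl group is the thermodynamically favoured isomer.

**Step 16**
Reactants: 27 (1(10)E,3Z,5S,6S,7R,8S)-5-(tert-butyldimethylsilyloxy)-2,2-dimethoxy-8-[(E)-2-methylbut-2-enoyloxy]germacra-1(10),3,11(13)-trien-12,6-olide
Product: 29 molephantinin, via dienone silyl ether 28 (not isolated)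
Conditions: 48% aq. HF, MeCN, 0 °C
Reagents that add atoms: water, O
Why: Aqueous acid hydrolyses the doubly allylic dimethyl ketal to the cross-conjugated dienone 28 and fluoride then cleaves the silyl ether (global deprotection) without touching any stereocenter.

**Compound list**

1 | 4-methoxy-2-methylphenol | COc1ccc(O)c(C)c1 | starting material
2 | 4,4-dimethoxy-2-methylcyclohexa-2,5-dien-1-one | COC1(OC)C=CC(=O)C(C)=C1 | intermediate
3 | isopropenylboronic acid pinacol ester (4,4,5,5-tetramethyl-2-(prop-1-en-2-yl)-1,3,2-dioxaborolane) | CC(=C)B1OC(C)(C)C(C)(C)O1 | starting material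
4 | (5R)-4,4-dimethoxy-2-methyl-5-(prop-1-en-2-yl)cyclohex-2-en-1-one | O=C1C(C)=CC(OC)(OC)[C@@H](C(C)=C)C1 | intermediate
5 | potassium (1S,6S)-5,5-dimethoxy-3-methyl-2-oxo-6-(prop-1-en-2-yl)cyclohex-3-en-1-olate | O=C1C(C)=CC(OC)(OC)[C@@H](C(C)=C)[C@@H]1[O-].[K+] | intermediate (not isolated)
6 | (5S,6S)-4,4-dimethoxy-2-methyl-5-(prop-1-en-2-yl)-6-(triethylsilyloxy)cyclohex-2-en-1-one | O=C1C(C)=CC(OC)(OC)[C@@H](C(C)=C)[C@@H]1O[Si](CC)(CC)CC | intermediate
7 | (1S,5S,6S)-4,4-dimethoxy-2-methyl-5-(prop-1-en-2-yl)-6-(triethylsilyloxy)cyclohex-2-en-1-ol | O[C@H]1C(C)=CC(OC)(OC)[C@@H](C(C)=C)[C@@H]1O[Si](CC)(CC)CC | intermediate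
8 | tert-butyl{[(1S,5S,6S)-4,4-dimethoxy-2-methyl-5-(prop-1-en-2-yl)-6-(triethylsilyloxy)cyclohex-2-en-1-yl]oxy}dimethylsilane | CC(C)(C)[Si](C)(C)O[C@H]1C(C)=CC(OC)(OC)[C@@H](C(C)=C)[C@@H]1O[Si](CC)(CC)CC | intermediate
9 | (1S,2S,6S)-2-(tert-butyldimethylsilyloxy)-5,5-dimethoxy-3-methyl-6-(prop-1-en-2-yl)cyclohex-3-en-1-ol | CC(C)(C)[Si](C)(C)O[C@H]1C(C)=CC(OC)(OC)[C@@H](C(C)=C)[C@@H]1O | intermediate
10 | (2S,6S)-2-(tert-butyldimethylsilyloxy)-5,5-dimethoxy-3-methyl-6-(prop-1-en-2-yl)cyclohex-3-en-1-one | CC(C)(C)[Si](C)(C)O[C@H]1C(C)=CC(OC)(OC)[C@@H](C(C)=C)C1=O | intermediate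
11 | 4-methoxybenzyl alcohol | COc1ccc(CO)cc1 | starting material
12 | trichloroethylene | ClC=C(Cl)Cl | starting material
13 | 1-({[(E)-1,2-dichloroethenyl]oxy}methyl)-4-methoxybenzene | COc1ccc(CO/C(Cl)=C\Cl)cc1 | intermediate
14 | lithium 2-[(4-methoxybenzyl)oxy]ethyn-1-ide | [Li+].[C-]#COCc1ccc(OC)cc1 | intermediate (not isolated)
15 | (1S,2S,6S)-2-(tert-butyldimethylsilyloxy)-5,5-dimethoxy-1-{[(4-methoxybenzyl)oxy]ethynyl}-3-methyl-6-(prop-1-en-2-yl)cyclohex-3-en-1-ol | O[C@]1(C#COCc2ccc(OC)cc2)[C@H](C(C)=C)C(OC)(OC)C=C(C)[C@@H]1O[Si](C)(C)C(C)(C)C | intermediate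
16 | (1R,2S,6S)-2-(tert-butyldimethylsilyloxy)-5,5-dimethoxy-1-{(E)-2-[(4-methoxybenzyl)oxy]ethenyl}-3-methyl-6-(prop-1-en-2-yl)cyclohex-3-en-1-ol | O[C@]1(/C=C/OCc2ccc(OC)cc2)[C@H](C(C)=C)C(OC)(OC)C=C(C)[C@@H]1O[Si](C)(C)C(C)(C)C | intermediate
17 | methyl bromoacetate | COC(=O)CBr | starting material
18 | potassium enolate of the ring-expanded ketone (C-6 oxido, C-6=C-7; 5S,8S) | [K+].[O-]/C1=C\[C@@H](OCc2ccc(OC)cc2)C/C(C)=C/C(OC)(OC)/C=C(/C)[C@@H]1O[Si](C)(C)C(C)(C)C | intermediate (not isolated)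
19 | methyl [(1(10)E,3Z,5S,7R,8S)-5-(tert-butyldimethylsilyloxy)-2,2-dimethoxy-8-(4-methoxybenzyloxy)-4,10-dimethyl-6-oxocyclodeca-1(10),3-dien-7-yl]acetate | O=C1[C@H](CC(=O)OC)[C@@H](OCc2ccc(OC)cc2)C/C(C)=C/C(OC)(OC)/C=C(/C)[C@@H]1O[Si](C)(C)C(C)(C)C | intermediate
20 | methyl [(1(10)E,3Z,5S,6S,7S,8S)-5-(tert-butyldimethylsilyloxy)-6-hydroxy-2,2-dimethoxy-8-(4-methoxybenzyloxy)-4,10-dimethylcyclodeca-1(10),3-dien-7-yl]acetate | O[C@H]1[C@H](CC(=O)OC)[C@@H](OCc2ccc(OC)cc2)C/C(C)=C/C(OC)(OC)/C=C(/C)[C@@H]1O[Si](C)(C)C(C)(C)C | intermediate (not isolated)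
21 | (1(10)E,3Z,5S,6S,7R,8S)-5-(tert-butyldimethylsilyloxy)-2,2-dimethoxy-8-(4-methoxybenzyloxy)germacra-1(10),3-dien-12,6-olide | C1C(=O)O[C@H]2[C@H]1[C@@H](OCc3ccc(OC)cc3)C/C(C)=C/C(OC)(OC)/C=C(/C)[C@@H]2O[Si](C)(C)C(C)(C)C | intermediate
22 | 11-(dimethylaminomethyl) derivative of 21 (C-11 configuration not defined) | CN(C)CC1C(=O)O[C@H]2[C@H]1[C@@H](OCc3ccc(OC)cc3)C/C(C)=C/C(OC)(OC)/C=C(/C)[C@@H]2O[Si](C)(C)C(C)(C)C | intermediate (not isolated)
23 | trimethylammonium iodide of 22 (C-11 configuration not defined) | C[N+](C)(C)CC1C(=O)O[C@H]2[C@H]1[C@@H](OCc3ccc(OC)cc3)C/C(C)=C/C(OC)(OC)/C=C(/C)[C@@H]2O[Si](C)(C)C(C)(C)C.[I-] | intermediate (not isolated)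
24 | (1(10)E,3Z,5S,6S,7R,8S)-5-(tert-butyldimethylsilyloxy)-2,2-dimethoxy-8-(4-methoxybenzyloxy)germacra-1(10),3,11(13)-trien-12,6-olide | C=C1C(=O)O[C@H]2[C@H]1[C@@H](OCc3ccc(OC)cc3)C/C(C)=C/C(OC)(OC)/C=C(/C)[C@@H]2O[Si](C)(C)C(C)(C)C | intermediate
25 | (1(10)E,3Z,5S,6S,7R,8S)-5-(tert-butyldimethylsilyloxy)-8-hydroxy-2,2-dimethoxygermacra-1(10),3,11(13)-trien-12,6-olide | C=C1C(=O)O[C@H]2[C@H]1[C@@H](O)C/C(C)=C/C(OC)(OC)/C=C(/C)[C@@H]2O[Si](C)(C)C(C)(C)C | intermediate
26 | (E)-2-methylbut-2-enoyl chloride (tigloyl chloride) | ClC(=O)/C(C)=C/C | starting material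
27 | (1(10)E,3Z,5S,6S,7R,8S)-5-(tert-butyldimethylsilyloxy)-2,2-dimethoxy-8-[(E)-2-methylbut-2-enoyloxy]germacra-1(10),3,11(13)-trien-12,6-olide | C=C1C(=O)O[C@H]2[C@H]1[C@@H](OC(=O)/C(C)=C/C)C/C(C)=C/C(OC)(OC)/C=C(/C)[C@@H]2O[Si](C)(C)C(C)(C)C | intermediate
28 | (1(10)E,3Z,5S,6S,7R,8S)-5-(tert-butyldimethylsilyloxy)-8-[(E)-2-methylbut-2-enoyloxy]-2-oxogermacra-1(10),3,11(13)-trien-12,6-olide | C=C1C(=O)O[C@H]2[C@H]1[C@@H](OC(=O)/C(C)=C/C)C/C(C)=C/C(=O)/C=C(/C)[C@@H]2O[Si](C)(C)C(C)(C)C | intermediate (not isolated)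
29 | molephantinin | C=C1C(=O)O[C@H]2[C@H]1[C@@H](OC(=O)/C(C)=C/C)C/C(C)=C/C(=O)/C=C(/C)[C@@H]2O | target

**Step count.** Total: 16 steps. Longest linear sequence: 15 steps (1 → 29 through steps 1–7 and 9–16; step 8 is a one-step side branch).

**Steps most likely to fail**

Step 11. The free potassium enolate may lose the C-8 alkoxide by β-elimination, or a 1,2-silyl shift may intervene, before C-alkylation occurs. The fallback sets out from 16 and comes back at 19. The rearrangement is run as before (KHMDS, 18-crown-6, THF) but the enolate is trapped at −78 °C with chlorotrimethylsilane as the trimethylsilyl enol ether of the ring-expanded ketone F1. Copper-catalysed cyclopropanation of this most electron-rich alkene with methyl diazoacetate (Cu(acac)2, CH2Cl2), expected from the peripheral face, gives the siloxycyclopropane ester F2. Fluoride-induced ring opening (Et3N·3HF, THF, 0 °C) then releases γ-keto ester 19 without passing through a free ketone enolate.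

Step 2. Insertion at the hindered β-carbon next to the ketal may be slow or poorly enantioselective, and the isopropenyl boronate may protodeboronate. The fallback sets out from 2 and comes back at 4. Copper-catalysed conjugate addition of isopropenylmagnesium bromide (CuBr·SMe2, THF, −40 °C) gives racemic 4,4-dimethoxy-2-methyl-5-(prop-1-en-2-yl)cyclohex-2-en-1-one F3. Preparative chromatography on a chiral stationary phase returns 4 and leaves the (5S)-enantiomer F4.

Step 12. Facial selectivity of hydride delivery to the conformationally mobile ten-membered ketone may be poor or reversed, so that the C-6 epimer forms and closes to the cis-fused lactone. The fallback sets out from 19 and comes back at 21. The reduction is then run to favour the other face (NaBH4, MeOH, −40 °C), giving the (6R)-hydroxy ester F5, which closes to the cis-fused 6-epi lactone F6. Saponification (LiOH, THF/H2O) and careful acidification give the (6R)-hydroxy acid F7. Intramolecular Mitsunobu lactonisation (PPh3, DIAD, THF) closes the ring with inversion at C-6 to give 21.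

**Further compounds**

F1 | step 11 | trimethylsilyl enol ether of the ring-expanded ketone | C[Si](C)(C)O/C1=C\[C@@H](OCc2ccc(OC)cc2)C/C(C)=C/C(OC)(OC)/C=C(/C)[C@@H]1O[Si](C)(C)C(C)(C)C
F2 | step 11 | siloxycyclopropane ester (ester-bearing carbon not defined) | COC(=O)C1[C@@]2(O[Si](C)(C)C)[C@H]1[C@@H](OCc3ccc(OC)cc3)C/C(C)=C/C(OC)(OC)/C=C(/C)[C@@H]2O[Si](C)(C)C(C)(C)C
F3 | step 2 | racemic 4,4-dimethoxy-2-methyl-5-(prop-1-en-2-yl)cyclohex-2-en-1-one | O=C1C(C)=CC(OC)(OC)C(C(C)=C)C1
F4 | step 2 | (5S)-4,4-dimethoxy-2-methyl-5-(prop-1-en-2-yl)cyclohex-2-en-1-one | O=C1C(C)=CC(OC)(OC)[C@H](C(C)=C)C1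
F5 | step 12 | (6R)-hydroxy ester (C-6 epimer of 20) | O[C@@H]1[C@H](CC(=O)OC)[C@@H](OCc2ccc(OC)cc2)C/C(C)=C/C(OC)(OC)/C=C(/C)[C@@H]1O[Si](C)(C)C(C)(C)C
F6 | step 12 | cis-fused 6-epi lactone (C-6 epimer of 21) | C1C(=O)O[C@@H]2[C@H]1[C@@H](OCc3ccc(OC)cc3)C/C(C)=C/C(OC)(OC)/C=C(/C)[C@@H]2O[Si](C)(C)C(C)(C)C
F7 | step 12 | (6R)-hydroxy acid | O[C@@H]1[C@H](CC(=O)O)[C@@H](OCc2ccc(OC)cc2)C/C(C)=C/C(OC)(OC)/C=C(/C)[C@@H]1O[Si](C)(C)C(C)(C)C
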